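**Strategy.** Ring numbering: C1 bears the side chain, C2 the methylene, C3 and C5 the bromines, C6 the methyl pair. C3 and C5 flank C4 in a 1,3-relationship, the pattern of a ketol, so the ring is cut at C3–C4; C1 with its chain derives from (S)-linalool after oxidative removal of the isopropylidene terminus. An intramolecular boron aldol joins the acetyl methyl carbon (C4) of an acyclic keto-enal to the α-methylene aldehyde carbon (C3): one operation closes the cyclohexane, keeps the exocyclic C2 methylene and sets the C3 hydroxyl trans to the chain. The precursor is a TES-protected 2-methylidene-4,4-dimethyl-5-oxohexanal carrying the linalool chain at its β-carbon; both ring oxygens are later replaced by bromine with inversion.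

Key step: step 7

Assumption: (S)-(+)-linalool of high enantiomeric purity is taken as a purchasable chiral-pool material.

Step 1
Reactants: 1 (S)-linalool
Product: 2 (S)-linalool triethylsilyl ether
Conditions: TESOTf, 2,6-lutidine, CH2Cl2, −78 → 0 °C
Reagents that add atoms: triethylsilyl trifluoromethanesulfonate, CC[Si](CC)(CC)OS(=O)(=O)C(F)(F)F
Why: O-silylation of the hindered tertiary allylic alcohol needs the silyl triflate with a hindered base, and the carbinol stereocentre is not touched.

Step 2
Reactants: 2 (S)-linalool triethylsilyl ether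
Product: 4 (4S)-4-methyl-4-(triethylsilyloxy)hex-5-enal, via ozonide 3 (not isolated)
Conditions: O3, Sudan Red 7B (indicator), CH2Cl2, −78 °C; then PPh3, −78 °C → rt
Reagents that add atoms: ozone, [O-][O+]=O
Why: Dye-indicated selective ozonolysis, in which the electron-rich trisubstituted alkene should be consumed well before the monosubstituted vinyl group on the silyloxy-bearing quaternary carbon, followed by reductive cleavage of the ozonide to the aldehyde.

Step 3
Reactants: 4 (4S)-4-methyl-4-(triethylsilyloxy)hex-5-enal; 5 2-(triphenylphosphoranylidene)acetaldehyde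
Product: 6 (2E,6S)-6-methyl-6-(triethylsilyloxy)octa-2,7-dienal
Conditions: toluene, 80 °C
Reagents that add atoms: none
Why: Wittig olefination with the stabilised formyl ylide should give the (E)-enal, the ylide being kept near one equivalent to limit a second homologation.

Step 4
Reactants: 7 3-methylbutan-2-one
Product: 8 trimethyl[(3-methylbut-2-en-2-yl)oxy]silane
Conditions: TMSCl, NaI, Et3N, MeCN, rt; fractional distillation
Reagents that add atoms: chlorotrimethylsilane, C[Si](C)(C)Cl
Why: Equilibrating enol silylation through iodotrimethylsilane formed in the flask should favour the more substituted (tetrasubstituted) silyl enol ether, which is freed from the terminal isomer by distillation.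

Step 5
Reactants: 6 (2E,6S)-6-methyl-6-(triethylsilyloxy)octa-2,7-dienal; 8 trimethyl[(3-methylbut-2-en-2-yl)oxy]silane
Product: 9 (3R)-4,4-dimethyl-3-[(3S)-3-methyl-3-(triethylsilyloxy)pent-4-en-1-yl]-5-oxohexanal
Conditions: (2S,5S)-5-benzyl-2-tert-butyl-3-methylimidazolidin-4-one (20 mol %), 2,4-dinitrobenzoic acid (20 mol %), CH2Cl2, H2O (2 equiv), −40 °C
Reagents that add atoms: none
Why: Iminium-catalysed Mukaiyama–Michael addition, in which the enol silane adds 1,4 to the (E)-iminium ion on the face remote from the benzyl group of the catalyst (the sense that gives R β-substituted aldehydes), so the new centre (later ring C1) is set R by the catalyst alone, independently of the remote carbinol, and the quaternary C6 is formed in the same bond.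

Step 6
Reactants: 9 (3R)-4,4-dimethyl-3-[(3S)-3-methyl-3-(triethylsilyloxy)pent-4-en-1-yl]-5-oxohexanal; 10 formaldehyde
Product: 11 (3R)-4,4-dimethyl-2-methylidene-3-[(3S)-3-methyl-3-(triethylsilyloxy)pent-4-en-1-yl]-5-oxohexanal
Conditions: 37% aq. CH2O, pyrrolidine (10 mol %), propionic acid (10 mol %), i-PrOH, 45 °C
Reagents that add atoms: none
Why: Amine-catalysed α-methylenation (Mannich condensation then elimination) occurs at the aldehyde α-CH2 only, because the hindered tert-alkyl methyl ketone forms an enamine far more slowly, and the β-stereocentre is not epimerisable.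

Step 7
Reactants: 11 (3R)-4,4-dimethyl-2-methylidene-3-[(3S)-3-methyl-3-(triethylsilyloxy)pent-4-en-1-yl]-5-oxohexanal
Product: 14 (3R,5S)-5-hydroxy-2,2-dimethyl-4-methylidene-3-[(3S)-3-methyl-3-(triethylsilyloxy)pent-4-en-1-yl]cyclohexan-1-one, via dibutylboron enolate 12 (not isolated), via dibutylboron aldolate 13 (not isolated)
Conditions: freshly prepared 11, n-Bu2BOTf, i-Pr2NEt, CH2Cl2 (0.02 M), −78 → −20 °C; then pH 7 buffer, MeOH, 30% H2O2, 0 °C
Reagents that add atoms: none
Why: n-Bu2BOTf/i-Pr2NEt enolises the only enolisable position, the acetyl methyl C4 (C6 is quaternary and the aldehyde α-carbon C2 is sp2), and the boron enolate 12 adds 1,2 to the aldehyde carbon C3 through a boron-bridged closed (Zimmerman–Traxler-type) transition state to give aldolate 13, which buffered oxidative work-up releases as the ketol. The closest known reaction type is the intramolecular aldol cyclisation of a 1,5-keto aldehyde stopped at the β-hydroxy ketone (the aldol half of a Robinson annulation), run here with a boron enolate as in boron aldol additions to α-methylene aldehydes. The ring closes in the 6-(enolendo)-exo-trig mode. The new C3 stereocentre is controlled by the C1 stereocentre: in the chair-like transition state the side chain lies pseudo-equatorial and the aldehyde oxygen must stand axial to reach the boron on the enolate oxygen (the s-trans enal geometry leads to the same result), so the hydroxyl should emerge trans to the chain. The step needs 1,2-addition in preference to 6-endo conjugate addition at the methylene, and cyclisation in preference to oligomerisation; the tightly bound, non-equilibrating boron aldolate at low temperature, the single possible enolate and high dilution should secure this.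

Step 8
Reactants: 14 (3R,5S)-5-hydroxy-2,2-dimethyl-4-methylidene-3-[(3S)-3-methyl-3-(triethylsilyloxy)pent-4-en-1-yl]cyclohexan-1-one
Product: 15 (1S,3S,5S)-4,4-dimethyl-6-methylidene-5-[(3S)-3-methyl-3-(triethylsilyloxy)pent-4-en-1-yl]cyclohexane-1,3-diol
Conditions: Me4NBH(OAc)3, MeCN–AcOH, −30 → −20 °C
Reagents that add atoms: none
Why: Evans–Saksena directed reduction, in which the C3 hydroxyl exchanges onto boron and delivers hydride intramolecularly to the same face of the C5 carbonyl, should give the 1,3-anti diol with C5–OH trans to C3–OH and cis to the chain.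

Step 9
Reactants: 15 (1S,3S,5S)-4,4-dimethyl-6-methylidene-5-[(3S)-3-methyl-3-(triethylsilyloxy)pent-4-en-1-yl]cyclohexane-1,3-diol
Product: 16 (1S,3S,5S)-5-(tert-butyldimethylsilyloxy)-2,2-dimethyl-4-methylidene-3-[(3S)-3-methyl-3-(triethylsilyloxy)pent-4-en-1-yl]cyclohexan-1-ol
Conditions: TBSCl (1.1 equiv), imidazole, DMF, 0 °C
Reagents that add atoms: tert-butyldimethylsilyl chloride, CC(C)(C)[Si](C)(C)Cl
Why: Kinetically selective O-silylation, since the allylic C3 hydroxyl (between sp2 C2 and a CH2) should react with TBSCl/imidazole much faster than the C5 hydroxyl next to the quaternary C6, leaving the neopentylic alcohol free with no stereocentre changed.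

Step 10
Reactants: 16 (1S,3S,5S)-5-(tert-butyldimethylsilyloxy)-2,2-dimethyl-4-methylidene-3-[(3S)-3-methyl-3-(triethylsilyloxy)pent-4-en-1-yl]cyclohexan-1-ol
Product: 17 tert-butyl({(1S,3R,5R)-5-bromo-4,4-dimethyl-2-methylidene-3-[(3S)-3-methyl-3-(triethylsilyloxy)pent-4-en-1-yl]cyclohexyl}oxy)dimethylsilane
Conditions: CBr4, n-Oct3P, toluene, 0 → 70 °C
Reagents that add atoms: carbon tetrabromide, BrC(Br)(Br)Br
Why: Appel bromination of a hindered secondary alcohol, in which bromide displaces the C5 alkoxyphosphonium by SN2 with inversion, expected to run through the chair with the leaving group axial (side chain axial, C3–OTBS equatorial) so that bromide enters equatorially and C5–Br ends trans to the chain, the non-ionising medium being chosen to hold back Wagner–Meerwein shifts.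

Step 11
Reactants: 17 tert-butyl({(1S,3R,5R)-5-bromo-4,4-dimethyl-2-methylidene-3-[(3S)-3-methyl-3-(triethylsilyloxy)pent-4-en-1-yl]cyclohexyl}oxy)dimethylsilane
Product: 18 (1S,3R,5R)-5-bromo-3-[(3S)-3-hydroxy-3-methylpent-4-en-1-yl]-4,4-dimethyl-2-methylidenecyclohexan-1-ol
Conditions: HF·pyridine, pyridine, THF, 0 °C → rt
Reagents that add atoms: none
Why: Buffered fluoride desilylation should cleave both the secondary TBS and the tertiary TES ether without affecting the secondary bromide or any stereocentre.

Step 12
Reactants: 18 (1S,3R,5R)-5-bromo-3-[(3S)-3-hydroxy-3-methylpent-4-en-1-yl]-4,4-dimethyl-2-methylidenecyclohexan-1-ol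
Product: 19 (3S)-5-[(1S,3R,5R)-3,5-dibromo-2,2-dimethyl-6-methylidenecyclohexyl]-3-methylpent-1-en-3-ol
Conditions: CBr4, PPh3, CH2Cl2, −20 → 0 °C
Reagents that add atoms: carbon tetrabromide, BrC(Br)(Br)Br
Why: Appel reaction, in which only the secondary allylic hydroxyl should form an alkoxyphosphonium at low temperature (the tertiary carbinol is too hindered) and bromide displaces it by SN2 with inversion, helped by relief of the 1,3-diaxial C3–O/C5–Br interaction, to give C3–Br cis to the chain, the low temperature being meant to suppress the SN2′ path to the transposed primary bromide.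

**Compound list**

1 | (S)-(+)-linalool, (3S)-3,7-dimethylocta-1,6-dien-3-ol | C=C[C@@](C)(O)CCC=C(C)C | starting material
2 | (S)-linalool triethylsilyl ether, triethyl{[(3S)-3,7-dimethylocta-1,6-dien-3-yl]oxy}silane | C=C[C@@](C)(O[Si](CC)(CC)CC)CCC=C(C)C | intermediate
3 | ozonide (1,2,4-trioxolane) of 2 at the trisubstituted alkene, not isolated | C=C[C@@](C)(O[Si](CC)(CC)CC)CCC1OOC(C)(C)O1 | intermediate
4 | (4S)-4-methyl-4-(triethylsilyloxy)hex-5-enal | C=C[C@@](C)(O[Si](CC)(CC)CC)CCC=O | intermediate
5 | 2-(triphenylphosphoranylidene)acetaldehyde | O=CC=P(c1ccccc1)(c1ccccc1)c1ccccc1 | starting material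
6 | (2E,6S)-6-methyl-6-(triethylsilyloxy)octa-2,7-dienal | C=C[C@@](C)(O[Si](CC)(CC)CC)CC/C=C/C=O | intermediate
7 | 3-methylbutan-2-one | CC(C)C(C)=O | starting material
8 | trimethyl[(3-methylbut-2-en-2-yl)oxy]silane | CC(C)=C(C)O[Si](C)(C)C | intermediate
9 | (3R)-4,4-dimethyl-3-[(3S)-3-methyl-3-(triethylsilyloxy)pent-4-en-1-yl]-5-oxohexanal | CC(=O)C(C)(C)[C@H](CC[C@](C)(O[Si](CC)(CC)CC)C=C)CC=O | intermediate
10 | formaldehyde | C=O | starting material
11 | (3R)-4,4-dimethyl-2-methylidene-3-[(3S)-3-methyl-3-(triethylsilyloxy)pent-4-en-1-yl]-5-oxohexanal (aldol precursor) | CC(=O)C(C)(C)[C@H](CC[C@](C)(O[Si](CC)(CC)CC)C=C)C(=C)C=O | intermediate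
12 | dibutylboron enolate of 11 (enolised at the acetyl methyl), not isolated | C=C(OB(CCCC)CCCC)C(C)(C)[C@H](CC[C@](C)(O[Si](CC)(CC)CC)C=C)C(=C)C=O | intermediate
13 | dibutylboron aldolate of 14 (O-boryl at C3), not isolated | C=C[C@@](C)(O[Si](CC)(CC)CC)CC[C@@H]1C(=C)[C@@H](OB(CCCC)CCCC)CC(=O)C1(C)C | intermediate
14 | (3R,5S)-5-hydroxy-2,2-dimethyl-4-methylidene-3-[(3S)-3-methyl-3-(triethylsilyloxy)pent-4-en-1-yl]cyclohexan-1-one (hydroxyl trans to the chain) | C=C[C@@](C)(O[Si](CC)(CC)CC)CC[C@@H]1C(=C)[C@@H](O)CC(=O)C1(C)C | intermediate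
15 | (1S,3S,5S)-4,4-dimethyl-6-methylidene-5-[(3S)-3-methyl-3-(triethylsilyloxy)pent-4-en-1-yl]cyclohexane-1,3-diol (anti diol; C3–OH trans, C5–OH cis to the chain) | C=C[C@@](C)(O[Si](CC)(CC)CC)CC[C@@H]1C(=C)[C@@H](O)C[C@H](O)C1(C)C | intermediate
16 | (1S,3S,5S)-5-(tert-butyldimethylsilyloxy)-2,2-dimethyl-4-methylidene-3-[(3S)-3-methyl-3-(triethylsilyloxy)pent-4-en-1-yl]cyclohexan-1-ol (C3–OTBS, C5–OH) | C=C[C@@](C)(O[Si](CC)(CC)CC)CC[C@@H]1C(=C)[C@@H](O[Si](C)(C)C(C)(C)C)C[C@H](O)C1(C)C | intermediate
17 | tert-butyl({(1S,3R,5R)-5-bromo-4,4-dimethyl-2-methylidene-3-[(3S)-3-methyl-3-(triethylsilyloxy)pent-4-en-1-yl]cyclohexyl}oxy)dimethylsilane (C5–Br trans to the chain) | C=C[C@@](C)(O[Si](CC)(CC)CC)CC[C@@H]1C(=C)[C@@H](O[Si](C)(C)C(C)(C)C)C[C@@H](Br)C1(C)C | intermediate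
18 | (1S,3R,5R)-5-bromo-3-[(3S)-3-hydroxy-3-methylpent-4-en-1-yl]-4,4-dimethyl-2-methylidenecyclohexan-1-ol | C=C[C@@](C)(O)CC[C@@H]1C(=C)[C@@H](O)C[C@@H](Br)C1(C)C | intermediate
19 | (3S)-5-[(1S,3R,5R)-3,5-dibromo-2,2-dimethyl-6-methylidenecyclohexyl]-3-methylpent-1-en-3-ol | C=C[C@@](C)(O)CC[C@@H]1C(=C)[C@H](Br)C[C@@H](Br)C1(C)C | target

**Step count and risks**

Total step count: 12. Longest linear sequence: 11 steps (1 to 19 through steps 1–3 and 5–12); step 4 is a one-step side branch.

Steps most likely to fail:

Step 7. Conjugate addition of the enolate to the methylene (6-endo) or intermolecular addition may compete with the 1,2-closure, the aldolate may revert or dehydrate on work-up, and facial control at C3 may be incomplete. Fallback: setting out from 11, a one-pot silyl triflate sequence (TMSOTf, i-Pr2NEt, CH2Cl2, −78 → 0 °C) would first convert the methyl ketone into the trimethylsilyl enol ether F1, which would then close onto the silyl-activated aldehyde in an intramolecular Mukaiyama aldol addition through an open transition state to give the O-trimethylsilyl ketol F2; brief treatment with dilute aqueous citric acid in THF would cleave the secondary trimethylsilyl ether and return the route at 14.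

Step 10. Ionisation with Wagner–Meerwein shift or ring contraction, or elimination, may outrun the slow SN2 displacement at the neopentylic C5, or the alkoxyphosphonium may simply fail to collapse. Fallback: setting out from 16, activation and displacement would be separated; chloromethanesulfonyl chloride and pyridine would give the isolable C5 chloromethanesulfonate F3, a leaving group less prone to ionise than a triflate, and a dissociated bromide (LiBr in N,N′-dimethylpropyleneurea, 40–60 °C) would displace it with inversion, rejoining the route at 17.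

Step 5. Addition of the hindered tetrasubstituted enol silane to the iminium ion may be sluggish or turn to 1,2-addition, and facial control at the future C1 may erode. Fallback: setting out from aldehyde 4, Knoevenagel condensation with dimethyl malonate (piperidine, AcOH) would give the alkylidene malonate F4. A copper(II)–bis(oxazoline)-catalysed Mukaiyama–Michael addition of 8, with the ligand enantiomer chosen for the R adduct, would give the malonate adduct F5. Krapcho demethoxycarbonylation (LiCl, wet DMSO, heat) would give the keto ester F6, LiAlH4 would reduce ester and ketone to the diol F7, and a double Swern oxidation would return the route at 9.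

**Further compounds**

F1 | step 7 | trimethylsilyl enol ether of 11 | C=C(O[Si](C)(C)C)C(C)(C)[C@H](CC[C@](C)(O[Si](CC)(CC)CC)C=C)C(=C)C=O
F2 | step 7 | O-trimethylsilyl ether of ketol 14 | C=C[C@@](C)(O[Si](CC)(CC)CC)CC[C@@H]1C(=C)[C@@H](O[Si](C)(C)C)CC(=O)C1(C)C
F3 | step 10 | C5 chloromethanesulfonate of 16 | C=C[C@@](C)(O[Si](CC)(CC)CC)CC[C@@H]1C(=C)[C@@H](O[Si](C)(C)C(C)(C)C)C[C@H](OS(=O)(=O)CCl)C1(C)C
F4 | step 5 | dimethyl 2-[(4S)-4-methyl-4-(triethylsilyloxy)hex-5-en-1-ylidene]malonate | C=C[C@@](C)(O[Si](CC)(CC)CC)CCC=C(C(=O)OC)C(=O)OC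
F5 | step 5 | dimethyl malonate Michael adduct (R at the new centre) | CC(=O)C(C)(C)[C@H](CC[C@](C)(O[Si](CC)(CC)CC)C=C)C(C(=O)OC)C(=O)OC
F6 | step 5 | methyl (3R)-4,4-dimethyl-3-[(3S)-3-methyl-3-(triethylsilyloxy)pent-4-en-1-yl]-5-oxohexanoate | CC(=O)C(C)(C)[C@H](CC[C@](C)(O[Si](CC)(CC)CC)C=C)CC(=O)OC
F7 | step 5 | (3R)-4,4-dimethyl-3-[(3S)-3-methyl-3-(triethylsilyloxy)pent-4-en-1-yl]hexane-1,5-diol (mixture at C5) | CC(O)C(C)(C)[C@H](CC[C@](C)(O[Si](CC)(CC)CC)C=C)CCO
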